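**Plan**

1. Ring A carries OMe at C1, H at C2, OH at C3, a benzyl at C4, the CH2CH2–ring B chain at C5 and a benzyl at C6. The meta C1/C3 oxygens are the imprint of a 1-methoxy-3-silyloxycyclohexa-1,3-diene, and C5/C6 with their two carbon substituents are the imprint of an alkyne. The retrosynthesis therefore cuts C4–C5 and C1–C6 (Alder–Rickert), after the C6 benzylic CH2 is taken back to a ketone that activates the alkyne.
2. Further cuts: the C4–CH2Ar bond of the diene (enolate benzylation of 3-methoxycyclohexenone); in the ynone the acyl–alkyne bond, the alkyne carbon added by homologation, the ring B–CH2 bond of the chain and the ring B diarylmethane bond, back to 4-bromo-2-hydroxybenzaldehyde.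
3. Forward: diene 6 in two steps; ring B fragment to ynone 16 in six steps; cycloaddition with ethylene loss then builds ring A, the only ring made in the route.
4. Ketone reduction, desilylation and one global hydrogenolysis finish the target.
5. Stereochemistry: the target is achiral; the stereocentres in 4, 11, 17, 19 and 20 are racemic and each is erased later.

Key step: step 9

Remark: ring A is numbered C1 (OMe) to C6 (the benzyl next to OMe) throughout, and LDA is taken as the commercial solution.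

**Step 1**
Reactants: 1 3-methoxycyclohex-2-en-1-one; 2 4-(benzyloxy)benzyl chloride
Product: 4 6-[4-(benzyloxy)benzyl]-3-methoxycyclohex-2-en-1-one (racemic), via lithium 5-methoxycyclohexa-1,5-dien-1-olate 3 (not isolated)
Conditions: LDA, THF, −78 °C; then 2, DMPU, −78 → 0 °C
Reagents that add atoms: none
Why: Kinetic deprotonation of the vinylogous ester occurs at the α′ carbon and the cross-conjugated lithium enolate should be C-alkylated by the reactive 4-alkoxybenzyl chloride (Stork–Danheiser enolate alkylation); the new stereocentre is racemic and disappears in step 2.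

**Step 2**
Reactants: 4 6-[4-(benzyloxy)benzyl]-3-methoxycyclohex-2-en-1-one
Product: 6 1-[4-(benzyloxy)benzyl]-2-(tert-butyldimethylsilyloxy)-4-methoxycyclohexa-1,3-diene, via lithium 2-[4-(benzyloxy)benzyl]-5-methoxycyclohexa-1,5-dien-1-olate 5 (not isolated)
Conditions: LDA, THF, −78 °C; then TBSCl, DMPU, −78 °C → rt; pentane/cold aq NaHCO3 work-up, filtration through Et3N-washed silica
Reagents that add atoms: tert-butyldimethylsilyl chloride, CC(C)(C)[Si](C)(C)Cl
Why: A second kinetic α′-deprotonation regenerates the cross-conjugated enolate, and O-silylation (silyl enol ether formation) should fix it as the 1-methoxy-3-silyloxy diene rather than the linearly conjugated isomer.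

**Step 3**
Reactants: 7 4-bromo-2-hydroxybenzaldehyde
Product: 8 2-(benzyloxy)-4-bromobenzaldehyde
Conditions: BnBr, K2CO3, DMF, rt
Reagents that add atoms: benzyl bromide, BrCc1ccccc1
Why: Williamson ether synthesis on an acidic ortho-formyl phenol should be clean and masks the ring B phenol in a form that the final hydrogenolysis removes.

**Step 4**
Reactants: 8 2-(benzyloxy)-4-bromobenzaldehyde; 9 1-(benzyloxy)-4-bromobenzene
Product: 11 [2-(benzyloxy)-4-bromophenyl][4-(benzyloxy)phenyl]methanol (racemic), via 4-(benzyloxy)phenylmagnesium bromide 10 (not isolated)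
Conditions: 9, Mg (I2 cat.), THF, reflux; then 8, THF, 0 °C; aq NH4Cl
Reagents that add atoms: none
Why: Grignard addition to the aldehyde is much faster than any bromine–magnesium exchange at the aryl bromide of 8 and forms the diarylmethane C–C bond; the carbinol centre is racemic and is removed in step 5.

**Step 5**
Reactants: 11 [2-(benzyloxy)-4-bromophenyl][4-(benzyloxy)phenyl]methanol
Product: 12 2-(benzyloxy)-1-[4-(benzyloxy)benzyl]-4-bromobenzene
Conditions: Et3SiH, TFA, CH2Cl2, 0 °C
Reagents that add atoms: none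
Why: Ionic hydrogenation: the benzhydryl cation, stabilised by an ortho and a para alkoxy group, forms readily in TFA and is trapped by the silane, while the aryl bromide and the benzyl ethers should survive the short cold exposure.

**Step 6**
Reactants: 12 2-(benzyloxy)-1-[4-(benzyloxy)benzyl]-4-bromobenzene
Product: 13 3-{3-(benzyloxy)-4-[4-(benzyloxy)benzyl]phenyl}propanal
Conditions: allyl alcohol, Pd(OAc)2 (5 mol %), Bu4NCl, NaHCO3, DMF, 80 °C
Reagents that add atoms: allyl alcohol, C=CCO
Why: Heck arylation of allyl alcohol under Jeffery conditions places the aryl group on the terminal carbon, and β-hydride elimination toward oxygen gives an enol that tautomerises to the 3-arylpropanal.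

**Step 7**
Reactants: 13 3-{3-(benzyloxy)-4-[4-(benzyloxy)benzyl]phenyl}propanal
Product: 14 2-(benzyloxy)-1-[4-(benzyloxy)benzyl]-4-(but-3-yn-1-yl)benzene
Conditions: dimethyl (1-diazo-2-oxopropyl)phosphonate, K2CO3, MeOH, 0 °C → rt
Reagents that add atoms: dimethyl (1-diazo-2-oxopropyl)phosphonate, COP(=O)(OC)C(=[N+]=[N-])C(C)=O
Why: Seyferth–Gilbert homologation with the Ohira–Bestmann reagent converts enolisable aliphatic aldehydes into terminal alkynes under mild carbonate conditions that leave the benzyl ethers untouched.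

**Step 8**
Reactants: 14 2-(benzyloxy)-1-[4-(benzyloxy)benzyl]-4-(but-3-yn-1-yl)benzene; 15 4-(benzyloxy)benzoyl chloride
Product: 16 5-{3-(benzyloxy)-4-[4-(benzyloxy)benzyl]phenyl}-1-[4-(benzyloxy)phenyl]pent-2-yn-1-one
Conditions: PdCl2(PPh3)2 (2 mol %), CuI (4 mol %), Et3N, THF, rt
Reagents that add atoms: none
Why: Acyl Sonogashira coupling of a terminal alkyl acetylene with an aroyl chloride gives the conjugated ynone directly at room temperature without a strong base.

**Step 9**
Reactants: 6 1-[4-(benzyloxy)benzyl]-2-(tert-butyldimethylsilyloxy)-4-methoxycyclohexa-1,3-diene; 16 5-{3-(benzyloxy)-4-[4-(benzyloxy)benzyl]phenyl}-1-[4-(benzyloxy)phenyl]pent-2-yn-1-one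
Product: 18 {2-(2-{3-(benzyloxy)-4-[4-(benzyloxy)benzyl]phenyl}ethyl)-3-[4-(benzyloxy)benzyl]-4-(tert-butyldimethylsilyloxy)-6-methoxyphenyl}[4-(benzyloxy)phenyl]methanone, via bicyclo[2.2.2]octa-2,5-diene cycloadduct 17 (not isolated)
Conditions: 6 (2 equiv), BHT (cat.), degassed mesitylene, base-washed sealed tube, 130 °C then 180 °C
Reagents that add atoms: none
Why: The ring-held cisoid diene 6, made electron-rich by its methoxy and silyloxy groups, should add across the electron-poor triple bond of 16 in a thermally allowed [4+2] cycloaddition to give bicyclic adduct 17, and further heating should expel the saturated CH2–CH2 bridge as ethylene by cycloreversion, with aromatisation as the driving force (Alder–Rickert reaction). The closest known reaction type is the Alder–Rickert arene synthesis from 1-alkoxy-3-silyloxycyclohexa-1,3-dienes and acetylenic esters or ketones. Ring A is closed by an untethered intermolecular cycloaddition that forms C4–C5 and C1–C6 in one event, and the six-membered ring persists after the two-carbon bridge is lost. No stereocentre remains, because the two bridgehead centres of 17 arise as a racemate and both become aromatic carbons. The step needs regioselectivity, and the diene should provide it: both oxygens direct electron density to the benzyl-bearing terminus (β to the silyloxy group and vinylogously δ to the methoxy group), so this carbon bonds to the electrophilic β-carbon of the ynone and the methoxy-bearing terminus bonds to the acyl-bearing carbon. Excess diene, a radical inhibitor and acid-free glass are meant to offset the slow addition at two fully substituted diene termini.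

**Step 10**
Reactants: 18 the ring A aryl ketone
Product: 19 {2-(2-{3-(benzyloxy)-4-[4-(benzyloxy)benzyl]phenyl}ethyl)-3-[4-(benzyloxy)benzyl]-4-(tert-butyldimethylsilyloxy)-6-methoxyphenyl}[4-(benzyloxy)phenyl]methanol (racemic)
Conditions: LiAlH4, THF, 0 °C → rt; aq potassium sodium tartrate work-up
Reagents that add atoms: none
Why: Hydride reduction with the small, reactive LiAlH4 should overcome the two ortho substituents flanking the diaryl ketone, and the racemic carbinol centre is removed in step 12.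

**Step 11**
Reactants: 19 the silylated diaryl carbinol
Product: 20 4-{[4-(benzyloxy)phenyl](hydroxy)methyl}-3-(2-{3-(benzyloxy)-4-[4-(benzyloxy)benzyl]phenyl}ethyl)-2-[4-(benzyloxy)benzyl]-5-methoxyphenol (racemic)
Conditions: TBAF, AcOH, THF, 0 °C
Reagents that add atoms: none
Why: Fluoride-mediated cleavage of the aryl silyl ether is fast, and buffering with acetic acid keeps the phenoxide from forming so that the ionisable benzhydrol is not pushed toward a quinone methide.

**Step 12**
Reactants: 20 the phenolic diaryl carbinol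
Product: 21 3-{2-[3-hydroxy-4-(4-hydroxybenzyl)phenyl]ethyl}-2,4-bis(4-hydroxybenzyl)-5-methoxyphenol (target)
Conditions: H2 (1 atm), Pd/C (10 wt % Pd), EtOAc–MeOH, HCl (cat.), rt
Reagents that add atoms: none
Why: Catalytic hydrogenolysis should cleave the four benzyl ethers and, with acid assistance, the doubly benzylic C–OH bond next to the 4-oxygenated aryl ring, so one operation delivers the C6 benzyl group and all remaining free phenols.

**Compound list**

1 | 3-methoxycyclohex-2-en-1-one | COC1=CC(=O)CCC1 | starting material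
2 | 4-(benzyloxy)benzyl chloride | ClCc1ccc(OCc2ccccc2)cc1 | starting material
3 | lithium 5-methoxycyclohexa-1,5-dien-1-olate | [Li+].COC1=CC([O-])=CCC1 | intermediate
4 | 6-[4-(benzyloxy)benzyl]-3-methoxycyclohex-2-en-1-one (racemic) | COC1=CC(=O)C(Cc2ccc(OCc3ccccc3)cc2)CC1 | intermediate
5 | lithium 2-[4-(benzyloxy)benzyl]-5-methoxycyclohexa-1,5-dien-1-olate | [Li+].COC1=CC([O-])=C(Cc2ccc(OCc3ccccc3)cc2)CC1 | intermediate
6 | 1-[4-(benzyloxy)benzyl]-2-(tert-butyldimethylsilyloxy)-4-methoxycyclohexa-1,3-diene | COC1=CC(O[Si](C)(C)C(C)(C)C)=C(Cc2ccc(OCc3ccccc3)cc2)CC1 | intermediate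
7 | 4-bromo-2-hydroxybenzaldehyde | O=Cc1ccc(Br)cc1O | starting material
8 | 2-(benzyloxy)-4-bromobenzaldehyde | O=Cc1ccc(Br)cc1OCc1ccccc1 | intermediate
9 | 1-(benzyloxy)-4-bromobenzene | Brc1ccc(OCc2ccccc2)cc1 | starting material
10 | 4-(benzyloxy)phenylmagnesium bromide | Br[Mg]c1ccc(OCc2ccccc2)cc1 | intermediate
11 | [2-(benzyloxy)-4-bromophenyl][4-(benzyloxy)phenyl]methanol (racemic) | OC(c1ccc(OCc2ccccc2)cc1)c1ccc(Br)cc1OCc1ccccc1 | intermediate
12 | 2-(benzyloxy)-1-[4-(benzyloxy)benzyl]-4-bromobenzene | Brc1ccc(Cc2ccc(OCc3ccccc3)cc2)c(OCc2ccccc2)c1 | intermediate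
13 | 3-{3-(benzyloxy)-4-[4-(benzyloxy)benzyl]phenyl}propanal | O=CCCc1ccc(Cc2ccc(OCc3ccccc3)cc2)c(OCc2ccccc2)c1 | intermediate
14 | 2-(benzyloxy)-1-[4-(benzyloxy)benzyl]-4-(but-3-yn-1-yl)benzene | C#CCCc1ccc(Cc2ccc(OCc3ccccc3)cc2)c(OCc2ccccc2)c1 | intermediate
15 | 4-(benzyloxy)benzoyl chloride | O=C(Cl)c1ccc(OCc2ccccc2)cc1 | starting material
16 | 5-{3-(benzyloxy)-4-[4-(benzyloxy)benzyl]phenyl}-1-[4-(benzyloxy)phenyl]pent-2-yn-1-one | O=C(C#CCCc1ccc(Cc2ccc(OCc3ccccc3)cc2)c(OCc2ccccc2)c1)c1ccc(OCc2ccccc2)cc1 | intermediate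
17 | {4-[4-(benzyloxy)benzyl]-3-(2-{3-(benzyloxy)-4-[4-(benzyloxy)benzyl]phenyl}ethyl)-5-(tert-butyldimethylsilyloxy)-1-methoxybicyclo[2.2.2]octa-2,5-dien-2-yl}[4-(benzyloxy)phenyl]methanone (racemic) | COC12CCC(Cc3ccc(OCc4ccccc4)cc3)(C(O[Si](C)(C)C(C)(C)C)=C1)C(CCc1ccc(Cc3ccc(OCc4ccccc4)cc3)c(OCc3ccccc3)c1)=C2C(=O)c1ccc(OCc2ccccc2)cc1 | intermediate
18 | {2-(2-{3-(benzyloxy)-4-[4-(benzyloxy)benzyl]phenyl}ethyl)-3-[4-(benzyloxy)benzyl]-4-(tert-butyldimethylsilyloxy)-6-methoxyphenyl}[4-(benzyloxy)phenyl]methanone | COc1cc(O[Si](C)(C)C(C)(C)C)c(Cc2ccc(OCc3ccccc3)cc2)c(CCc2ccc(Cc3ccc(OCc4ccccc4)cc3)c(OCc3ccccc3)c2)c1C(=O)c1ccc(OCc2ccccc2)cc1 | intermediate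
19 | {2-(2-{3-(benzyloxy)-4-[4-(benzyloxy)benzyl]phenyl}ethyl)-3-[4-(benzyloxy)benzyl]-4-(tert-butyldimethylsilyloxy)-6-methoxyphenyl}[4-(benzyloxy)phenyl]methanol (racemic) | COc1cc(O[Si](C)(C)C(C)(C)C)c(Cc2ccc(OCc3ccccc3)cc2)c(CCc2ccc(Cc3ccc(OCc4ccccc4)cc3)c(OCc3ccccc3)c2)c1C(O)c1ccc(OCc2ccccc2)cc1 | intermediate
20 | 4-{[4-(benzyloxy)phenyl](hydroxy)methyl}-3-(2-{3-(benzyloxy)-4-[4-(benzyloxy)benzyl]phenyl}ethyl)-2-[4-(benzyloxy)benzyl]-5-methoxyphenol (racemic) | COc1cc(O)c(Cc2ccc(OCc3ccccc3)cc2)c(CCc2ccc(Cc3ccc(OCc4ccccc4)cc3)c(OCc3ccccc3)c2)c1C(O)c1ccc(OCc2ccccc2)cc1 | intermediate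
21 | 3-{2-[3-hydroxy-4-(4-hydroxybenzyl)phenyl]ethyl}-2,4-bis(4-hydroxybenzyl)-5-methoxyphenol | COc1cc(O)c(Cc2ccc(O)cc2)c(CCc2ccc(Cc3ccc(O)cc3)c(O)c2)c1Cc1ccc(O)cc1 | target

**Step count and risks**

Total: 12 steps. Longest linear sequence: 10 steps (steps 3 to 12, from 4-bromo-2-hydroxybenzaldehyde); the diene branch (steps 1 and 2) joins at step 9.

Steps most likely to fail:

Step 9. The cycloaddition may be slow because both diene termini are fully substituted. During long heating the diene may isomerise by 1,5-hydrogen shift or lose its silyl enol ether, and the ynone may polymerise. The fallback sets out from alkyne 14 and moves the aryl–carbon bond formation to after the cycloaddition, so that a smaller and more electrophilic dienophile is used. Deprotonation of 14 with n-BuLi in THF at −78 °C and formylation with DMF (inverse quench into aqueous KH2PO4) should give 5-{3-(benzyloxy)-4-[4-(benzyloxy)benzyl]phenyl}pent-2-ynal F1. Heating F1 with diene 6 in toluene (90 °C, then 150 °C) should pass through 4-[4-(benzyloxy)benzyl]-3-(2-{3-(benzyloxy)-4-[4-(benzyloxy)benzyl]phenyl}ethyl)-5-(tert-butyldimethylsilyloxy)-1-methoxybicyclo[2.2.2]octa-2,5-diene-2-carbaldehyde F2, and loss of ethylene should give 2-(2-{3-(benzyloxy)-4-[4-(benzyloxy)benzyl]phenyl}ethyl)-3-[4-(benzyloxy)benzyl]-4-(tert-butyldimethylsilyloxy)-6-methoxybenzaldehyde F3. Addition of Grignard reagent 10 to F3 in THF at 0 °C then returns to the route at carbinol 19, bypassing ketone 18.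

Step 6. The Heck reaction of an electron-rich aryl bromide may stall, or may insert with the wrong regiochemistry and give branched or unsaturated by-products. The fallback sets out from bromide 12 and uses a B-alkyl Suzuki–Miyaura coupling, which fixes the linear connectivity. Hydroboration of acrolein diethyl acetal with 9-BBN-H in THF gives 9-(3,3-diethoxypropyl)-9-borabicyclo[3.3.1]nonane F4. Coupling of F4 with 12 (PdCl2(dppf), K3PO4, THF–DMF–H2O, 60 °C) should give 2-(benzyloxy)-1-[4-(benzyloxy)benzyl]-4-(3,3-diethoxypropyl)benzene F5. Hydrolysis of F5 with 1 M HCl in THF returns to the route at aldehyde 13.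

Step 12. Hydrogenolysis of the crowded benzylic C–OH bond may be incomplete while the benzyl ethers cleave, and the free hydroxy carbinol made in step 11 may ionise and oligomerise on handling. The fallback sets out from carbinol 19 and removes the benzylic oxygen by ionic hydrogenation before any phenol is unmasked. Et3SiH and TFA in CH2Cl2 at −20 °C should give tert-butyl[3-(2-{3-(benzyloxy)-4-[4-(benzyloxy)benzyl]phenyl}ethyl)-2,4-bis[4-(benzyloxy)benzyl]-5-methoxyphenoxy]dimethylsilane F6. TBAF buffered with AcOH in THF should give 3-(2-{3-(benzyloxy)-4-[4-(benzyloxy)benzyl]phenyl}ethyl)-2,4-bis[4-(benzyloxy)benzyl]-5-methoxyphenol F7. Hydrogenolysis of F7 (H2, Pd/C, EtOAc–MeOH), which now cleaves only benzyl ethers, returns to the route at target 21.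

**Further compounds**

F1 | step 9 | 5-{3-(benzyloxy)-4-[4-(benzyloxy)benzyl]phenyl}pent-2-ynal | O=CC#CCCc1ccc(Cc2ccc(OCc3ccccc3)cc2)c(OCc2ccccc2)c1
F2 | step 9 | 4-[4-(benzyloxy)benzyl]-3-(2-{3-(benzyloxy)-4-[4-(benzyloxy)benzyl]phenyl}ethyl)-5-(tert-butyldimethylsilyloxy)-1-methoxybicyclo[2.2.2]octa-2,5-diene-2-carbaldehyde (racemic) | COC12CCC(Cc3ccc(OCc4ccccc4)cc3)(C(O[Si](C)(C)C(C)(C)C)=C1)C(CCc1ccc(Cc3ccc(OCc4ccccc4)cc3)c(OCc3ccccc3)c1)=C2C=O
F3 | step 9 | 2-(2-{3-(benzyloxy)-4-[4-(benzyloxy)benzyl]phenyl}ethyl)-3-[4-(benzyloxy)benzyl]-4-(tert-butyldimethylsilyloxy)-6-methoxybenzaldehyde | COc1cc(O[Si](C)(C)C(C)(C)C)c(Cc2ccc(OCc3ccccc3)cc2)c(CCc2ccc(Cc3ccc(OCc4ccccc4)cc3)c(OCc3ccccc3)c2)c1C=O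
F4 | step 6 | 9-(3,3-diethoxypropyl)-9-borabicyclo[3.3.1]nonane | CCOC(CCB1C2CCCC1CCC2)OCC
F5 | step 6 | 2-(benzyloxy)-1-[4-(benzyloxy)benzyl]-4-(3,3-diethoxypropyl)benzene | CCOC(CCc1ccc(Cc2ccc(OCc3ccccc3)cc2)c(OCc2ccccc2)c1)OCC
F6 | step 12 | tert-butyl[3-(2-{3-(benzyloxy)-4-[4-(benzyloxy)benzyl]phenyl}ethyl)-2,4-bis[4-(benzyloxy)benzyl]-5-methoxyphenoxy]dimethylsilane | COc1cc(O[Si](C)(C)C(C)(C)C)c(Cc2ccc(OCc3ccccc3)cc2)c(CCc2ccc(Cc3ccc(OCc4ccccc4)cc3)c(OCc3ccccc3)c2)c1Cc1ccc(OCc2ccccc2)cc1
F7 | step 12 | 3-(2-{3-(benzyloxy)-4-[4-(benzyloxy)benzyl]phenyl}ethyl)-2,4-bis[4-(benzyloxy)benzyl]-5-methoxyphenol | COc1cc(O)c(Cc2ccc(OCc3ccccc3)cc2)c(CCc2ccc(Cc3ccc(OCc4ccccc4)cc3)c(OCc3ccccc3)c2)c1Cc1ccc(OCc2ccccc2)cc1
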